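**Plan**

- Retrosynthesis: cut the aryl O–Si bond, then C1'–C2' of the side chain (with C1' taken to the ketone level), then the ring bond C8a–C1 (arene plus oxirane), then the oxirane C–O bonds, then the C=C bond of a (Z)-pent-2-enyl chain.
- Forward: the five-carbon chain is built on the dimethoxyphenyl ring and epoxidized, the saturated six-membered ring (the only ring made) is closed onto ring A, and the 4-oxystyryl unit is joined afterwards as a vinyl iodide.
- Stereochemistry: Sharpless epoxidation with L-(+)-diethyl tartrate fixes both oxirane carbons of the Z-allylic alcohol. The ring closure inverts the attacked carbon, which turns the cis-oxirane into the cis C1/C2 pair. C1' comes from a chelation-controlled 1,3-syn reduction directed by the C2 hydroxyl, and the E alkene from a Takai olefination.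
- Enabling feature: C8a–C1–C2–OH is a 2-arylethanol unit inside the saturated ring, and C1 also bears the oxygenated carbon C1', so C1'/C1/C2 map onto a 2,3-epoxy alcohol opened at its inner carbon. C8a lies para to the C6 methoxy group and is tied to the oxirane through C4a–C4–C3, which makes the closure a 6-endo arene attack.

Key step: step 5

Remark: tetralin locants (C1–C8a) and side-chain locants (C1'–C3') are used for all intermediates; the descriptor at C1 changes between intermediates only because substituent priorities change; 12 is carried as both C1' epimers because step 9 erases that centre.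

**Route**

Step 1
Reactants: 1 3-(3,4-dimethoxyphenyl)propan-1-ol
Product: 2 3-(3,4-dimethoxyphenyl)propanal
Conditions: TEMPO (10 mol %), PhI(OAc)2 (1.1 equiv), CH2Cl2, rt
Reagents that add atoms: none
Why: The TEMPO/PhI(OAc)2 oxidation of a primary alcohol should stop cleanly at the aldehyde and leave the electron-rich arene untouched.

Step 2
Reactants: 2 3-(3,4-dimethoxyphenyl)propanal; 3 methyl 2-[bis(2,2,2-trifluoroethoxy)phosphoryl]acetate
Product: 4 methyl (2Z)-5-(3,4-dimethoxyphenyl)pent-2-enoate
Conditions: KN(SiMe3)2, 18-crown-6, THF, −78 °C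
Reagents that add atoms: none
Why: The Still–Gennari olefination, with its electron-poor phosphonate and a dissociated potassium counter-ion, eliminates under kinetic control and should give the Z-enoate that a cis-oxirane requires.

Step 3
Reactants: 4 methyl (2Z)-5-(3,4-dimethoxyphenyl)pent-2-enoate
Product: 5 (2Z)-5-(3,4-dimethoxyphenyl)pent-2-en-1-ol
Conditions: iBu2AlH (2.5 equiv), CH2Cl2, −78 °C; Rochelle salt work-up
Reagents that add atoms: none
Why: The 1,2-reduction of an enoate by iBu2AlH at low temperature should give the allylic alcohol without touching the Z geometry.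

Step 4
Reactants: 5 (2Z)-5-(3,4-dimethoxyphenyl)pent-2-en-1-ol
Product: 6 [(2S,3R)-3-[2-(3,4-dimethoxyphenyl)ethyl]oxiran-2-yl]methanol
Conditions: Ti(OiPr)4 (10 mol %), L-(+)-diethyl tartrate (12 mol %), t-BuOOH (2 equiv, in decane), 4 Å molecular sieves, CH2Cl2, −20 °C
Reagents that add atoms: tert-butyl hydroperoxide, CC(C)(C)OO
Why: In the Sharpless asymmetric epoxidation the titanium tartrate complex delivers oxygen to one enantioface of the hydroxyl-bound alkene, and L-(+)-diethyl tartrate should give the (2S,3R) cis-epoxy alcohol as it does with other Z-allylic alcohols, which react more slowly and somewhat less selectively than E ones so that loading and time are adjusted.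

Step 5
Reactants: 6 [(2S,3R)-3-[2-(3,4-dimethoxyphenyl)ethyl]oxiran-2-yl]methanol
Product: 7 (1R,2R)-1-(hydroxymethyl)-6,7-dimethoxy-1,2,3,4-tetrahydronaphthalen-2-ol
Conditions: SnCl4 (30 mol %), CH2Cl2, −78 → −20 °C; aq. NaHCO3
Reagents that add atoms: none
Why: SnCl4 binds the oxirane oxygen, the ring A carbon para to a methoxy group attacks the oxirane carbon that bears CH2OH from the side opposite to its C–O bond, and loss of the ring proton restores the arene, so that the C8a–C1 bond and the C2 hydroxyl arise in one event. The closest known reaction type is the Lewis-acid-promoted intramolecular Friedel–Crafts epoxy-arene cyclization of aryl-tethered epoxides and 2,3-epoxy alcohols, which gives 2-tetralols and cyclic 1,3-diols. The saturated six-membered ring closes in the 6-endo mode with respect to the oxirane, both oxirane carbons becoming ring atoms. The new stereocenter C1 is controlled by inversion at the attacked oxirane carbon, so the cis-oxirane from step 4 should give the cis C1/C2 pair, while C2 keeps its C–O bond and its configuration. The step needs 6-endo over 5-exo opening and attack para instead of ortho to a methoxy group; the two-carbon tether cannot bring the arene to the rear of the distal oxirane carbon through a five-membered transition state, and the ortho position flanked by the chain is hindered.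

Step 6
Reactants: 7 (1R,2R)-1-(hydroxymethyl)-6,7-dimethoxy-1,2,3,4-tetrahydronaphthalen-2-ol
Product: 8 (1S,2R)-2-hydroxy-6,7-dimethoxy-1,2,3,4-tetrahydronaphthalene-1-carbaldehyde
Conditions: TEMPO (10 mol %), PhI(OAc)2 (1.1 equiv), CH2Cl2, 0 °C → rt; used crude
Reagents that add atoms: none
Why: The TEMPO/PhI(OAc)2 oxidation is selective for the primary hydroxyl of a 1,3-diol and runs without base, which should protect the epimerizable C1 of the β-hydroxy aldehyde.

Step 7
Reactants: 9 4-[(tert-butyldimethylsilyl)oxy]benzaldehyde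
Product: 10 tert-butyl-[4-[(E)-2-iodoethenyl]phenoxy]dimethylsilane
Conditions: CHI3 (2 equiv), CrCl2 (6 equiv), THF, 0 °C → rt
Reagents that add atoms: iodoform, IC(I)I
Why: The Takai olefination should convert the aromatic aldehyde into the vinyl iodide with high E selectivity while the aryl silyl ether stays inert.

Step 8
Reactants: 8 (1S,2R)-2-hydroxy-6,7-dimethoxy-1,2,3,4-tetrahydronaphthalene-1-carbaldehyde; 10 tert-butyl-[4-[(E)-2-iodoethenyl]phenoxy]dimethylsilane
Product: 12 (1S,2R)-1-[(2E)-3-[4-(tert-butyldimethylsilyloxy)phenyl]-1-hydroxyprop-2-en-1-yl]-6,7-dimethoxy-1,2,3,4-tetrahydronaphthalen-2-ol (both epimers at C1'), via alkenylchromium dichloride 11 (not isolated)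
Conditions: CrCl2 (4 equiv), NiCl2 (2 mol %), DMF, rt
Reagents that add atoms: none
Why: In the Nozaki–Hiyama–Kishi coupling the non-basic alkenylchromium reagent should add to the aldehyde with retention of the E geometry and tolerate the free hydroxyl and the acidic C1–H, and the configuration of the new carbinol does not matter because step 9 erases it.

Step 9
Reactants: 12 (1S,2R)-1-[(2E)-3-[4-(tert-butyldimethylsilyloxy)phenyl]-1-hydroxyprop-2-en-1-yl]-6,7-dimethoxy-1,2,3,4-tetrahydronaphthalen-2-ol
Product: 13 (2E)-3-[4-(tert-butyldimethylsilyloxy)phenyl]-1-[(1S,2R)-2-hydroxy-6,7-dimethoxy-1,2,3,4-tetrahydronaphthalen-1-yl]prop-2-en-1-one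
Conditions: MnO2 (activated, excess), CH2Cl2, rt
Reagents that add atoms: none
Why: The MnO2 oxidation acts only on the allylic hydroxyl and is neutral and heterogeneous, so it should spare the C2 hydroxyl, the C1 stereocenter and the silyl ether.

Step 10
Reactants: 13 (2E)-3-[4-(tert-butyldimethylsilyloxy)phenyl]-1-[(1S,2R)-2-hydroxy-6,7-dimethoxy-1,2,3,4-tetrahydronaphthalen-1-yl]prop-2-en-1-one
Product: 15 (1S,2R)-1-[(1S,2E)-3-[4-(tert-butyldimethylsilyloxy)phenyl]-1-hydroxyprop-2-en-1-yl]-6,7-dimethoxy-1,2,3,4-tetrahydronaphthalen-2-ol, via diethylboron chelate 14 (not isolated)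
Conditions: Et2BOMe (1.1 equiv), THF/MeOH (4:1), −78 °C; NaBH4, −78 °C; aq. NH4Cl, then co-evaporation with MeOH
Reagents that add atoms: none
Why: In the Narasaka–Prasad reduction the boron ties the C2 oxygen and the ketone into a six-membered chelate that is cis-fused to the tetralin, and external hydride should add 1,2 to the carbonyl from the convex face (anti to C3 and C8a), which gives the 1,3-syn diol, that is S at C1'.

Step 11
Reactants: 15 (1S,2R)-1-[(1S,2E)-3-[4-(tert-butyldimethylsilyloxy)phenyl]-1-hydroxyprop-2-en-1-yl]-6,7-dimethoxy-1,2,3,4-tetrahydronaphthalen-2-ol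
Product: 16 (1S,2R)-1-[(1S,2E)-1-hydroxy-3-(4-hydroxyphenyl)prop-2-en-1-yl]-6,7-dimethoxy-1,2,3,4-tetrahydronaphthalen-2-ol
Conditions: Bu4NF (1.1 equiv), AcOH (1.1 equiv), THF, 0 °C
Reagents that add atoms: none
Why: Fluoride-mediated desilylation should cleave the aryl silyl ether, and the acetic acid buffer keeps the medium near neutral for the acid- and base-sensitive 4-hydroxycinnamyl alcohol.

**Compound list**

1 | 3-(3,4-dimethoxyphenyl)propan-1-ol | OCCCc1ccc(OC)c(OC)c1 | starting material
2 | 3-(3,4-dimethoxyphenyl)propanal | O=CCCc1ccc(OC)c(OC)c1 | intermediate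
3 | methyl 2-[bis(2,2,2-trifluoroethoxy)phosphoryl]acetate | COC(=O)CP(=O)(OCC(F)(F)F)OCC(F)(F)F | starting material
4 | methyl (2Z)-5-(3,4-dimethoxyphenyl)pent-2-enoate | COC(=O)/C=C\CCc1ccc(OC)c(OC)c1 | intermediate
5 | (2Z)-5-(3,4-dimethoxyphenyl)pent-2-en-1-ol | OC/C=C\CCc1ccc(OC)c(OC)c1 | intermediate
6 | [(2S,3R)-3-[2-(3,4-dimethoxyphenyl)ethyl]oxiran-2-yl]methanol | OC[C@@H]1O[C@@H]1CCc1ccc(OC)c(OC)c1 | intermediate
7 | (1R,2R)-1-(hydroxymethyl)-6,7-dimethoxy-1,2,3,4-tetrahydronaphthalen-2-ol | COc1cc2c(cc1OC)[C@H](CO)[C@H](O)CC2 | intermediate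
8 | (1S,2R)-2-hydroxy-6,7-dimethoxy-1,2,3,4-tetrahydronaphthalene-1-carbaldehyde | COc1cc2c(cc1OC)[C@H](C=O)[C@H](O)CC2 | intermediate
9 | 4-[(tert-butyldimethylsilyl)oxy]benzaldehyde | O=Cc1ccc(O[Si](C)(C)C(C)(C)C)cc1 | starting material
10 | tert-butyl-[4-[(E)-2-iodoethenyl]phenoxy]dimethylsilane | I/C=C/c1ccc(O[Si](C)(C)C(C)(C)C)cc1 | intermediate
11 | [(E)-2-[4-(tert-butyldimethylsilyloxy)phenyl]ethenyl]chromium dichloride | Cl[Cr](Cl)/C=C/c1ccc(O[Si](C)(C)C(C)(C)C)cc1 | intermediate
12 | (1S,2R)-1-[(2E)-3-[4-(tert-butyldimethylsilyloxy)phenyl]-1-hydroxyprop-2-en-1-yl]-6,7-dimethoxy-1,2,3,4-tetrahydronaphthalen-2-ol (both C1' epimers) | COc1cc2c(cc1OC)[C@H](C(O)/C=C/c1ccc(O[Si](C)(C)C(C)(C)C)cc1)[C@H](O)CC2 | intermediate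
13 | (2E)-3-[4-(tert-butyldimethylsilyloxy)phenyl]-1-[(1S,2R)-2-hydroxy-6,7-dimethoxy-1,2,3,4-tetrahydronaphthalen-1-yl]prop-2-en-1-one | COc1cc2c(cc1OC)[C@H](C(=O)/C=C/c1ccc(O[Si](C)(C)C(C)(C)C)cc1)[C@H](O)CC2 | intermediate
14 | (2E)-3-[4-(tert-butyldimethylsilyloxy)phenyl]-1-[(1S,2R)-2-(diethylboranyloxy)-6,7-dimethoxy-1,2,3,4-tetrahydronaphthalen-1-yl]prop-2-en-1-one (ketone oxygen bound to boron) | COc1cc2c(cc1OC)[C@H](C(=O)/C=C/c1ccc(O[Si](C)(C)C(C)(C)C)cc1)[C@H](OB(CC)CC)CC2 | intermediate
15 | (1S,2R)-1-[(1S,2E)-3-[4-(tert-butyldimethylsilyloxy)phenyl]-1-hydroxyprop-2-en-1-yl]-6,7-dimethoxy-1,2,3,4-tetrahydronaphthalen-2-ol | COc1cc2c(cc1OC)[C@H]([C@@H](O)/C=C/c1ccc(O[Si](C)(C)C(C)(C)C)cc1)[C@H](O)CC2 | intermediate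
16 | (1S,2R)-1-[(1S,2E)-1-hydroxy-3-(4-hydroxyphenyl)prop-2-en-1-yl]-6,7-dimethoxy-1,2,3,4-tetrahydronaphthalen-2-ol | COc1cc2c(cc1OC)[C@H]([C@@H](O)/C=C/c1ccc(O)cc1)[C@H](O)CC2 | target

**Step count and risks**

Total step count: 11. Longest linear sequence: 10 (steps 1–6 and 8–11, from 1 to 16); step 7 is a one-step side branch.

Steps most likely to fail:

1. Step 5. The oxirane may open at the wrong carbon (5-exo arene attack or chloride delivery), or rearrange by hydride shift before the arene attacks. The fallback replaces the oxirane opening by a carbenoid ring closure followed by an enzymatic dynamic kinetic resolution; it sets out from 2 and comes back at 7. SnCl2-catalysed homologation of 2 with methyl diazoacetate (Roskamp reaction) should give methyl 5-(3,4-dimethoxyphenyl)-3-oxopentanoate F1. Diazo transfer with 4-acetamidobenzenesulfonyl azide and Et3N should give methyl 2-diazo-5-(3,4-dimethoxyphenyl)-3-oxopentanoate F2. Rh2(OAc)4 in CH2Cl2 should close the ring by carbenoid substitution on ring A para to the methoxy group and give methyl 6,7-dimethoxy-2-oxo-1,2,3,4-tetrahydronaphthalene-1-carboxylate F3. A ketoreductase (NADPH, glucose and glucose dehydrogenase for recycling, pH 7 buffer), picked from a panel for the cis product, should reduce the rapidly racemizing β-keto ester to methyl (1S,2R)-2-hydroxy-6,7-dimethoxy-1,2,3,4-tetrahydronaphthalene-1-carboxylate F4. LiAlH4 in THF at 0 °C should then give 7.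

2. Step 8. The β-hydroxy aldehyde may epimerize at C1 or lose water by β-elimination before or during the chromium-mediated coupling. The fallback forms the C1'–C2' bond at the carboxylic acid oxidation level; it sets out from 7 and comes back at 13, so that steps 6, 8 and 9 are bypassed. Selective oxidation of the primary hydroxyl of 7 (TEMPO, NaOCl cat., NaClO2, buffered MeCN) should give (1S,2R)-2-hydroxy-6,7-dimethoxy-1,2,3,4-tetrahydronaphthalene-1-carboxylic acid F5. Coupling with N,O-dimethylhydroxylamine hydrochloride (EDC·HCl, HOBt, N-methylmorpholine) should give the Weinreb amide (1S,2R)-2-hydroxy-N,6,7-trimethoxy-N-methyl-1,2,3,4-tetrahydronaphthalene-1-carboxamide F6. Iodine–lithium exchange on 10 (t-BuLi, Et2O, −78 °C) should give [(E)-2-[4-(tert-butyldimethylsilyloxy)phenyl]ethenyl]lithium F7. An excess of this reagent should add to F6, whose C2 alkoxide shields C1 from deprotonation, and give 13 after work-up.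

3. Step 4. Enantiofacial discrimination may be incomplete and turnover slow with the Z-allylic alcohol. The fallback replaces reliance on catalyst control by enrichment through a crystalline derivative; it sets out from 6 and comes back at 6. Acylation with 4-nitrobenzoyl chloride (Et3N, DMAP cat.) should give [(2S,3R)-3-[2-(3,4-dimethoxyphenyl)ethyl]oxiran-2-yl]methyl 4-nitrobenzoate F8, which is recrystallized to raise the enantiomeric purity and then cleaved with K2CO3 (cat.) in MeOH at 0 °C back to 6.

**Further compounds**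

F1 | step 5 | methyl 5-(3,4-dimethoxyphenyl)-3-oxopentanoate | COC(=O)CC(=O)CCc1ccc(OC)c(OC)c1
F2 | step 5 | methyl 2-diazo-5-(3,4-dimethoxyphenyl)-3-oxopentanoate | COC(=O)C(=[N+]=[N-])C(=O)CCc1ccc(OC)c(OC)c1
F3 | step 5 | methyl 6,7-dimethoxy-2-oxo-1,2,3,4-tetrahydronaphthalene-1-carboxylate | COC(=O)C1C(=O)CCc2cc(OC)c(OC)cc12
F4 | step 5 | methyl (1S,2R)-2-hydroxy-6,7-dimethoxy-1,2,3,4-tetrahydronaphthalene-1-carboxylate | COc1cc2c(cc1OC)[C@H](C(=O)OC)[C@H](O)CC2
F5 | step 8 | (1S,2R)-2-hydroxy-6,7-dimethoxy-1,2,3,4-tetrahydronaphthalene-1-carboxylic acid | COc1cc2c(cc1OC)[C@H](C(=O)O)[C@H](O)CC2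
F6 | step 8 | (1S,2R)-2-hydroxy-N,6,7-trimethoxy-N-methyl-1,2,3,4-tetrahydronaphthalene-1-carboxamide | COc1cc2c(cc1OC)[C@H](C(=O)N(C)OC)[C@H](O)CC2
F7 | step 8 | [(E)-2-[4-(tert-butyldimethylsilyloxy)phenyl]ethenyl]lithium | [Li]/C=C/c1ccc(O[Si](C)(C)C(C)(C)C)cc1
F8 | step 4 | [(2S,3R)-3-[2-(3,4-dimethoxyphenyl)ethyl]oxiran-2-yl]methyl 4-nitrobenzoate | O=C(OC[C@@H]1O[C@@H]1CCc1ccc(OC)c(OC)c1)c1ccc(cc1)[N+](=O)[O-]
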